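**Retrosynthetic overview**

1. Marchantin C has four benzene rings: ring A (1,2,4-trisubstituted phenol ring), ring B (para-phenylene), ring C (1,2,3-trisubstituted phenol ring) and ring D (meta-phenylene). It is traced back to a macrocyclic Z-stilbene bis(methyl ether) by alkene hydrogenation and O-demethylation.
2. The strategy rests on the CH2–CH2 bridge between C4 of ring B (para to its ether oxygen) and C1 of ring C (next to its ether oxygen). This is an isolated two-carbon unit between two aryl carbons, so both aryl–carbon bonds are cut at once, giving an open-chain diiodide and a Z-configured C2 bis-stannane.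
3. The diiodide comes from the dianiline by double Sandmeyer iodination. The dianiline comes from a dinitrostilbene by one hydrogenation, which also sets the ring A–CH2CH2–ring D bridge.
4. The dinitrostilbene comes from a Wittig union of a ring A aldehyde with a ring D benzylphosphonium salt. Each half is a diaryl ether made by nitro-activated SNAr (ring A–O–ring B and ring C–O–ring D).
5. Ring order: the four benzene rings are bought. The 18-membered macrocycle is the only ring formed, in the double Stille coupling.

Key step: step 8

Remark on the chemistry: the Z-distannane is treated as not reliably available from catalogues and is therefore made in step 7. The Wittig product is carried on as its E/Z mixture because step 5 saturates the double bond.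

**Route**

Step 1
Reactants: 1 isovanillin (3-hydroxy-4-methoxybenzaldehyde); 2 1-fluoro-4-nitrobenzene
Product: 3 4-methoxy-3-(4-nitrophenoxy)benzaldehyde
Conditions: K2CO3, DMF, 100 °C
Reagents that add atoms: none
Why: SNAr etherification in which the para-nitro group activates the fluoride toward the phenoxide of 1, and the non-enolisable aldehyde is inert to carbonate.

Step 2
Reactants: 4 3-hydroxybenzyl alcohol; 5 2-fluoro-3-nitroanisole
Product: 6 [3-(2-methoxy-6-nitrophenoxy)phenyl]methanol
Conditions: K2CO3, DMF, 90 °C
Reagents that add atoms: none
Why: SNAr etherification activated by the ortho-nitro group, and carbonate deprotonates only the phenol, so the benzylic hydroxyl should not be arylated.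

Step 3
Reactants: 6 [3-(2-methoxy-6-nitrophenoxy)phenyl]methanol
Product: 7 {[3-(2-methoxy-6-nitrophenoxy)phenyl]methyl}triphenylphosphonium bromide
Conditions: PPh3·HBr, MeCN, reflux
Reagents that add atoms: triphenylphosphine hydrobromide, [Br-].[PH+](c1ccccc1)(c1ccccc1)c1ccccc1
Why: Acid-promoted substitution of the protonated benzylic alcohol by triphenylphosphine gives the phosphonium salt in one operation, with water as leaving group and the nitro and ether groups untouched.

Step 4
Reactants: 7 {[3-(2-methoxy-6-nitrophenoxy)phenyl]methyl}triphenylphosphonium bromide; 3 4-methoxy-3-(4-nitrophenoxy)benzaldehyde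
Product: 9 4-methoxy-3'-(2-methoxy-6-nitrophenoxy)-3-(4-nitrophenoxy)stilbene (E/Z mixture), via phosphonium ylide 8 (not isolated)
Conditions: K2CO3, 18-crown-6 (cat.), CH2Cl2, reflux
Reagents that add atoms: none
Why: Wittig olefination of a semi-stabilised benzylic ylide with an aromatic aldehyde joins the ring A and ring D halves, and the alkene geometry is irrelevant because the double bond is saturated in step 5.

Step 5
Reactants: 9 4-methoxy-3'-(2-methoxy-6-nitrophenoxy)-3-(4-nitrophenoxy)stilbene (E/Z mixture)
Product: 10 2-(3-{2-[3-(4-aminophenoxy)-4-methoxyphenyl]ethyl}phenoxy)-3-methoxyaniline (dianiline)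
Conditions: H2 (1 atm), 10% Pd/C, EtOAc/MeOH, rt
Reagents that add atoms: none
Why: Catalytic hydrogenation over palladium on carbon should saturate the stilbene and reduce both nitro groups to amines in one operation, while diaryl and methyl ethers are inert.

Step 6
Reactants: 10 2-(3-{2-[3-(4-aminophenoxy)-4-methoxyphenyl]ethyl}phenoxy)-3-methoxyaniline
Product: 12 1-iodo-2-(3-{2-[3-(4-iodophenoxy)-4-methoxyphenyl]ethyl}phenoxy)-3-methoxybenzene (open-chain diiodide), via bis-diazonium ditosylate 11 (not isolated)
Conditions: p-TsOH·H2O, NaNO2, KI, MeCN/H2O, 10 °C to rt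
Reagents that add atoms: potassium iodide, [K+].[I-]; sodium nitrite, [Na+].[O-]N=O, and p-toluenesulfonic acid, Cc1ccc(cc1)S(=O)(=O)O (the last two leave atoms only in intermediate 11)
Why: Double diazotisation followed by Sandmeyer-type iododediazoniation, which needs no copper salt because iodide itself reduces the diazonium ion by single-electron transfer and the aryl radical is captured by iodine.

Step 7
Reactants: 13 hexabutyldistannane; 14 acetylene
Product: 15 (Z)-1,2-bis(tributylstannyl)ethene
Conditions: Pd(PPh3)4 (2 mol%), acetylene (1 atm), dioxane, 60 °C, dark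
Reagents that add atoms: none
Why: Palladium-catalysed syn-distannation of an alkyne, in which the Sn–Sn bond adds to zerovalent palladium, acetylene inserts and reductive elimination places both tin groups on the same side, hence Z.

Step 8
Reactants: 12 open-chain diiodide; 15 (Z)-1,2-bis(tributylstannyl)ethene
Product: 17 dehydromarchantin C dimethyl ether (macrocyclic Z-stilbene with the Z double bond between ring B and ring C), via Z-styrylstannane 16 (not isolated)
Conditions: Pd(PPh3)4 (20 mol%), degassed DMF, 75 °C, 12 and 15 (1.05 equiv) added together by syringe pump over 12 h, final concentration about 2 mM, dark; aq. KF work-up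
Reagents that add atoms: none
Why: Zerovalent palladium should insert first into the unhindered C–I bond of ring B, and transmetalation with one vinyl–tin bond of 15 followed by reductive elimination gives styrylstannane 16; a second oxidative addition at the ring C iodide, slower because it lies next to the aryloxy group, is followed by intramolecular tin-to-palladium transfer of the vinyl carbon and reductive elimination. The closest known reaction type is the double Stille stitching macrocyclisation of a dihalide with a 1,2-distannylethene. The 18-membered ring is closed in the second coupling by an endo-type macrocyclisation, in which the ring C arylpalladium iodide (divalent palladium) and the vinylstannane at the other end of the same chain meet in a cyclic transmetalation and the ring C–vinyl bond forms on reductive elimination. No stereocentre is formed, and the Z geometry of the new alkene is inherited from 15 because Stille transmetalation and reductive elimination retain alkene configuration; the cis arrangement also lets two carbons span C4 of ring B and C1 of ring C without strain. The step needs the first coupling to be intermolecular and the second intramolecular, which the simultaneous slow addition at high dilution secures by keeping the stationary concentration of 16 low, and the order in which the two iodides react does not matter because both orders lead to 17.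

Step 9
Reactants: 17 dehydromarchantin C dimethyl ether
Product: 18 marchantin C dimethyl ether
Conditions: H2 (1 atm), 10% Pd/C, EtOAc, rt
Reagents that add atoms: none
Why: Catalytic hydrogenation of the cis-stilbene gives the CH2–CH2 bridge, and the molecule has no benzylic C–O or C–halogen bond that could be hydrogenolysed.

Step 10
Reactants: 18 marchantin C dimethyl ether
Product: 20 marchantin C, via bis(dibromoboryl) ether 19 (not isolated)
Conditions: BBr3, CH2Cl2, −78 °C to rt; then H2O
Reagents that add atoms: boron tribromide, BrB(Br)Br (its atoms stay only in intermediate 19; 20 keeps none)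
Why: Lewis acid cleavage of aryl methyl ethers by BBr3 (bromide attacks the methyl group of the boron-complexed ether) frees both phenols, while diaryl ethers are not cleaved under these conditions.

**Compound list**

1 | isovanillin | COc1ccc(C=O)cc1O | starting material
2 | 1-fluoro-4-nitrobenzene | O=[N+]([O-])c1ccc(F)cc1 | starting material
3 | 4-methoxy-3-(4-nitrophenoxy)benzaldehyde | COc1ccc(C=O)cc1Oc1ccc(cc1)[N+](=O)[O-] | intermediate
4 | 3-hydroxybenzyl alcohol | OCc1cccc(O)c1 | starting material
5 | 2-fluoro-3-nitroanisole | COc1cccc([N+](=O)[O-])c1F | starting material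
6 | [3-(2-methoxy-6-nitrophenoxy)phenyl]methanol | COc1cccc([N+](=O)[O-])c1Oc1cccc(CO)c1 | intermediate
7 | {[3-(2-methoxy-6-nitrophenoxy)phenyl]methyl}triphenylphosphonium bromide | COc1cccc([N+](=O)[O-])c1Oc1cccc(C[P+](c2ccccc2)(c2ccccc2)c2ccccc2)c1.[Br-] | intermediate
8 | phosphonium ylide of 7 | COc1cccc([N+](=O)[O-])c1Oc1cccc(C=P(c2ccccc2)(c2ccccc2)c2ccccc2)c1 | intermediate
9 | 4-methoxy-3'-(2-methoxy-6-nitrophenoxy)-3-(4-nitrophenoxy)stilbene (E/Z mixture) | COc1ccc(C=Cc2cccc(Oc3c(OC)cccc3[N+](=O)[O-])c2)cc1Oc1ccc(cc1)[N+](=O)[O-] | intermediate
10 | 2-(3-{2-[3-(4-aminophenoxy)-4-methoxyphenyl]ethyl}phenoxy)-3-methoxyaniline | COc1ccc(CCc2cccc(Oc3c(OC)cccc3N)c2)cc1Oc1ccc(N)cc1 | intermediate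
11 | bis-diazonium ditosylate of 10 | COc1ccc(CCc2cccc(Oc3c(OC)cccc3[N+]#N)c2)cc1Oc1ccc(cc1)[N+]#N.Cc1ccc(cc1)S(=O)(=O)[O-].Cc1ccc(cc1)S(=O)(=O)[O-] | intermediate
12 | 1-iodo-2-(3-{2-[3-(4-iodophenoxy)-4-methoxyphenyl]ethyl}phenoxy)-3-methoxybenzene | Ic1ccc(cc1)Oc1cc(ccc1OC)CCc1cccc(c1)Oc1c(I)cccc1OC | intermediate
13 | hexabutyldistannane | CCCC[Sn](CCCC)(CCCC)[Sn](CCCC)(CCCC)CCCC | starting material
14 | acetylene | C#C | starting material
15 | (Z)-1,2-bis(tributylstannyl)ethene | CCCC[Sn](CCCC)(CCCC)/C=C\[Sn](CCCC)(CCCC)CCCC | intermediate
16 | Z-styrylstannane (ring B coupled, ring C iodide intact) | CCCC[Sn](CCCC)(CCCC)/C=C\c1ccc(cc1)Oc1cc(ccc1OC)CCc1cccc(c1)Oc1c(I)cccc1OC | intermediate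
17 | dehydromarchantin C dimethyl ether (macrocyclic Z-stilbene) | COc1ccc2cc1Oc1ccc(cc1)/C=C\c1cccc(OC)c1Oc1cccc(c1)CC2 | intermediate
18 | marchantin C dimethyl ether | COc1ccc2cc1Oc1ccc(cc1)CCc1cccc(OC)c1Oc1cccc(c1)CC2 | intermediate
19 | bis(dibromoboryl) ether of marchantin C | BrB(Br)Oc1ccc2cc1Oc1ccc(cc1)CCc1cccc(OB(Br)Br)c1Oc1cccc(c1)CC2 | intermediate
20 | marchantin C | Oc1ccc2cc1Oc1ccc(cc1)CCc1cccc(O)c1Oc1cccc(c1)CC2 | target

**Step count**

Total steps: 10. Longest linear sequence: 8 (steps 2, 3, 4, 5, 6, 8, 9, 10).

**Steps most likely to fail, with fallbacks**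

1. Step 8. The second coupling may proceed between molecules and give oligomers instead of closing the ring. The styrylstannane may also be lost by protodestannylation or by Z-to-E isomerisation before it cyclises. The fallback sets out from 12 and closes the same bridge by carbonyl coupling. Palladium-catalysed reductive carbonylation of both C–I bonds (CO, Bu3SnH added slowly, Pd(PPh3)4, THF, 50 °C) should give 2-(3-{2-[3-(4-formylphenoxy)-4-methoxyphenyl]ethyl}phenoxy)-3-methoxybenzaldehyde F1. Intramolecular McMurry coupling (TiCl4, Zn, pyridine, THF, reflux, high dilution) should then give the macrocyclic stilbene F2, whose alkene geometry is immaterial. Hydrogenation of F2 under the conditions of step 9 comes back to the route at 18.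

2. Step 6. Two diazonium groups must each be captured by iodide in one operation. Either may instead be lost by hydrolysis, by azo coupling with amine not yet diazotised, or by intramolecular arylation of ring D from the ring C aryl radical. The fallback sets out from 1 and carries both iodides in from bought building blocks, so that no diazonium chemistry is needed.
   - Chan–Lam coupling of 1 with 4-iodophenylboronic acid (Cu(OAc)2, pyridine, 4 Å MS, CH2Cl2, air, rt) should give 3-(4-iodophenoxy)-4-methoxybenzaldehyde F3.
   - The same coupling of 2-iodo-6-methoxyphenol with [3-(hydroxymethyl)phenyl]boronic acid should give [3-(2-iodo-6-methoxyphenoxy)phenyl]methanol F4.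
   - PPh3·HBr in refluxing MeCN converts F4 into {[3-(2-iodo-6-methoxyphenoxy)phenyl]methyl}triphenylphosphonium bromide F5.
   - K2CO3 and 18-crown-6 in CH2Cl2 generate the ylide F6, which reacts with F3 in a Wittig olefination to give 3-(4-iodophenoxy)-3'-(2-iodo-6-methoxyphenoxy)-4-methoxystilbene (E/Z mixture) F7.
   - Diimide reduction of F7 (TsNHNH2, NaOAc, THF/H2O, reflux) saturates the alkene without touching the C–I bonds and comes back to the route at 12.

3. Step 7. Oxidative addition of the Sn–Sn bond of hexabutyldistannane to zerovalent palladium may be too slow for useful conversion, and the Z-distannane may isomerise toward the E isomer on heating or in light during purification. The fallback sets out from 14 and uses the more reactive hexamethyldistannane under the same catalysis (Pd(PPh3)4, dioxane, rt to 60 °C) to give (Z)-1,2-bis(trimethylstannyl)ethene F8. F8 takes the place of 15 in step 8. There it should pass through the trimethylstannyl Z-styrylstannane F9 and come back to the route at 17. The trimethyltin compounds call for stricter containment.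

**Further compounds**

F1 | step 8 | 2-(3-{2-[3-(4-formylphenoxy)-4-methoxyphenyl]ethyl}phenoxy)-3-methoxybenzaldehyde | O=Cc1ccc(cc1)Oc1cc(ccc1OC)CCc1cccc(c1)Oc1c(C=O)cccc1OC
F2 | step 8 | macrocyclic stilbene from McMurry coupling (alkene geometry as formed) | COc1ccc2cc1Oc1ccc(cc1)C=Cc1cccc(OC)c1Oc1cccc(c1)CC2
F3 | step 6 | 3-(4-iodophenoxy)-4-methoxybenzaldehyde | COc1ccc(C=O)cc1Oc1ccc(I)cc1
F4 | step 6 | [3-(2-iodo-6-methoxyphenoxy)phenyl]methanol | COc1cccc(I)c1Oc1cccc(CO)c1
F5 | step 6 | {[3-(2-iodo-6-methoxyphenoxy)phenyl]methyl}triphenylphosphonium bromide | COc1cccc(I)c1Oc1cccc(C[P+](c2ccccc2)(c2ccccc2)c2ccccc2)c1.[Br-]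
F6 | step 6 | phosphonium ylide of F5 | COc1cccc(I)c1Oc1cccc(C=P(c2ccccc2)(c2ccccc2)c2ccccc2)c1
F7 | step 6 | 3-(4-iodophenoxy)-3'-(2-iodo-6-methoxyphenoxy)-4-methoxystilbene (E/Z mixture) | COc1ccc(C=Cc2cccc(Oc3c(OC)cccc3I)c2)cc1Oc1ccc(I)cc1
F8 | step 7 | (Z)-1,2-bis(trimethylstannyl)ethene | C[Sn](C)(C)/C=C\[Sn](C)(C)C
F9 | step 7 | trimethylstannyl Z-styrylstannane (ring B coupled, ring C iodide intact) | C[Sn](C)(C)/C=C\c1ccc(cc1)Oc1cc(ccc1OC)CCc1cccc(c1)Oc1c(I)cccc1OC
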